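**Assumption:** the target SMILES has no stereocentre or stereodescriptor, and the marchantin macrocycle interconverts its conformers freely at room temperature. I therefore treat the compound as achiral, so no stereocontrol is needed. The one alkene geometry created in step 5 is erased in step 6.

## Retrosynthetic overview
1. All four arenes are purchased. The only ring built is the 18-membered macrocycle, which is closed last.
2. The final step hydrogenates a macrocyclic A–CH=CH–B stilbene and removes the ring-B O-benzyl group in the same operation.
3. The macrocycle comes from an intramolecular McMurry coupling of an open-chain dialdehyde, with one CHO on ring A and one on ring B.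
4. Both diaryl ethers (D–O–A and B–O–C) are made by SNAr on fluorobenzaldehydes, so the same two CHO groups activate the SNAr and later serve as the McMurry handles.
5. The saturated C–CH2CH2–D bridge is made directly by hydroboration and B-alkyl Suzuki coupling of 3-vinylphenol with a ring-D aryl bromide.

## Route

**Step 1**
Reactants: 1, 5-bromo-2-methoxyphenol; 2, 4-fluorobenzaldehyde
Product: 3, 4-(5-bromo-2-methoxyphenoxy)benzaldehyde
Conditions: K2CO3 (2 equiv), DMF, 130 °C
Reagents that add atoms: 4-fluorobenzaldehyde (2), O=Cc1ccc(F)cc1
Why: This is an SNAr reaction in which the para-CHO activates fluoride toward the phenoxide, while the unactivated aryl bromide stays inert.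

**Step 2**
Reactants: 4, 3-vinylphenol; 3
Product: 5, 4-{5-[2-(3-hydroxyphenyl)ethyl]-2-methoxyphenoxy}benzaldehyde
Conditions: (i) 4 (1.3 equiv), 9-BBN (2.2 equiv per 4), THF, 0 °C to rt; (ii) 3 M aq K3PO4 until H2 evolution stops, then 3, PdCl2(dppf) (5 mol %), THF/DMF, 60 °C; NH4Cl work-up, with no H2O2 because of the Dakin risk
Reagents that add atoms: none
Why: Anti-Markovnikov hydroboration followed by B-alkyl Suzuki–Miyaura coupling gives the CH2CH2 bridge directly (9-BBN contributes only H), because one equivalent of 9-BBN masks the phenol as ArO–BBN (hydrolysed by base) and residual B–H is quenched before aldehyde 3 is added.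

**Step 3**
Reactants: 6, 2-fluoro-3-hydroxybenzaldehyde; 7, benzyl bromide
Product: 8, 3-(benzyloxy)-2-fluorobenzaldehyde
Conditions: BnBr (1.1 equiv), K2CO3, DMF, rt
Reagents that add atoms: benzyl bromide (7), BrCc1ccccc1
Why: This Williamson O-benzylation is much faster at rt than any self-SNAr, and it installs a group that is removed without an extra step in the final hydrogenation.

**Step 4**
Reactants: 5; 8 (1.3 equiv)
Product: 9, 3-(benzyloxy)-2-(3-{2-[3-(4-formylphenoxy)-4-methoxyphenyl]ethyl}phenoxy)benzaldehyde (open-chain dialdehyde)
Conditions: Cs2CO3 (1.5 equiv), DMF, 100 °C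
Reagents that add atoms: 3-(benzyloxy)-2-fluorobenzaldehyde (8), O=Cc1cccc(OCc2ccccc2)c1F
Why: In this SNAr reaction the unhindered ring-C phenoxide displaces the fluoride activated by the ortho-CHO, and because F is a far better leaving group than ArO, the existing 4-aryloxybenzaldehyde ether is not exchanged at 100 °C.

**Step 5**
Reactants: 9
Product: 10, O-benzyl-dehydromarchantin P, the 18-membered macrocycle with an A–CH=CH–B stilbene bridge (Z major; geometry does not matter)
Conditions: TiCl4/Zn, pyridine, THF, reflux; 9 added by syringe pump over about 20 h (final concentration about 1 mM); aq K2CO3 quench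
Reagents that add atoms: none
Why: Intramolecular McMurry coupling under pseudo-high dilution joins the two aryl aldehydes reductively with loss of both carbonyl oxygens, ethers are tolerated, and any partial loss of benzyl is harmless because it comes off in the next step.

**Step 6**
Reactants: 10
Product: 11, marchantin P
Conditions: H2 (1 atm), 10 % Pd/C, EtOAc/EtOH, rt
Reagents that add atoms: none
Why: Catalytic hydrogenation saturates the stilbene and hydrogenolyses the aryl benzyl ether in one operation, leaving the OMe and the diaryl ethers intact.

## Compound list
1 | 5-bromo-2-methoxyphenol | COc1ccc(Br)cc1O | starting material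
2 | 4-fluorobenzaldehyde | O=Cc1ccc(F)cc1 | starting material
3 | 4-(5-bromo-2-methoxyphenoxy)benzaldehyde | COc1ccc(Br)cc1Oc1ccc(C=O)cc1 | intermediate
4 | 3-vinylphenol | C=Cc1cccc(O)c1 | starting material
5 | 4-{5-[2-(3-hydroxyphenyl)ethyl]-2-methoxyphenoxy}benzaldehyde | COc1ccc(CCc2cccc(O)c2)cc1Oc1ccc(C=O)cc1 | intermediate
6 | 2-fluoro-3-hydroxybenzaldehyde | O=Cc1cccc(O)c1F | starting material
7 | benzyl bromide | BrCc1ccccc1 | starting material
8 | 3-(benzyloxy)-2-fluorobenzaldehyde | O=Cc1cccc(OCc2ccccc2)c1F | intermediate
9 | 3-(benzyloxy)-2-(3-{2-[3-(4-formylphenoxy)-4-methoxyphenyl]ethyl}phenoxy)benzaldehyde | COc1ccc(CCc2cccc(Oc3c(C=O)cccc3OCc3ccccc3)c2)cc1Oc1ccc(C=O)cc1 | intermediate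
10 | O-benzyl-dehydromarchantin P (macrocyclic Z-stilbene) | COc1ccc2cc1Oc1ccc(cc1)/C=C\c1cccc(OCc3ccccc3)c1Oc1cccc(c1)CC2 | intermediate
11 | marchantin P (C29H26O4) | COc1ccc2cc1Oc1ccc(cc1)CCc1cccc(O)c1Oc1cccc(c1)CC2 | target

## Summary
Total steps: 6
Longest linear sequence: 5 (steps 1, 2, 4, 5, 6). Step 3 is a one-step side branch.

Steps most likely to fail:
1. **Step 5, McMurry macrocyclisation.** The risks are ring strain from the para-phenylene, oligomer formation and arrest at the pinacol. Fallback:
   - Reduce 9 to the diol (NaBH4) and convert it to the bis(benzylic bromide) (PBr3).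
   - Close the ring by an intramolecular Wurtz-type reductive coupling (Na/tetraphenylethene or Ni(0)), which gives the saturated bridge directly.
   - Remove the benzyl group by hydrogenolysis.
2. **Step 4, SNAr on the doubly ortho-flanked fluoride with an advanced phenol.** The reaction may be slow, and forcing it could scramble the existing ether. Fallback: change the assembly order, which costs one extra step and gives the same dialdehyde 9.
   - Make the hindered ether first from 8 and cheap 3-bromophenol.
   - Couple that bromide by B-alkyl Suzuki with 2-methoxy-5-vinylphenol, obtained by Wittig methylenation of isovanillin.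
   - Install ring A last with the much more reactive 4-fluorobenzaldehyde.
3. **Step 2, B-alkyl Suzuki with a free phenol, an aldehyde and an electron-rich bromide.** The risks are aldehyde reduction and protodeboronation. Fallback: Sonogashira coupling of 3 with 3-ethynylphenol, followed by chemoselective hydrogenation of the diarylalkyne over Pd/C poisoned with Ph2S, which spares ArCHO. This also gives 5, at the cost of one extra step.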